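The neighbour run at 25 °C stands beside the two flasks below, and before repeating them we want one figure that can be reckoned by hand and then watched.

    complex + complex ⇌ resting dimer (K1 = 1.6 × 10⁵ /M, k1 = 78000 /M/s, Ea1 = 28.0 kJ/mol, ΔH1 = −31.0 kJ/mol)
    complex → free enzyme + product (k2 = 250 /s, Ea2 = 55.0 kJ/mol)
    free enzyme → unfolded enzyme (k3 = 0.0039 /s, Ea3 = 267 kJ/mol)
    free enzyme → spent catalyst (k4 = 0.046 /s, Ea4 = 84.0 kJ/mol)
    substrate + free enzyme ⇌ complex (K5 = 29 /M, k5 = 1.8 × 10⁷ /M/s, Ea5 = 18.0 kJ/mol, ΔH5 = −49.0 kJ/mol)
    (constants at 20 °C)

| setting | gamma | delta |
|---|---|---|
| substrate | 0.020 M | 0.020 M |
| free enzyme | 0.01 mol% | 0.01 mol% |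
| temperature | 50 °C | 20 °C |
| time | 20 s | 20 s |

* the best flask by amount of product, in percent of the substrate charged; "all alike" if 1.5 percentage points covers them all (gamma / delta / all alike)
* amount of product at the end, in percent of the substrate charged, gamma
* amount of product at the end, in percent of the substrate charged, delta

- percent here means substrate units held: one resting dimer counts as two
- where a step has two of a species, its rate is k times that concentration squared, and two are used at each turn
- the list of constants is for 20 °C, to be carried to other temperatures by the activation energies and enthalpies

We climb down the ladder of rates in delta, fastest first. In delta complex falls apart at 6.21 × 10⁵ /s, far faster than it turns to product at 250 /s, so binding stays in balance, with complex to free enzyme at 0.580 while [substrate] stays near its charge. In delta the turning of complex is the rate-limiting step of the round, and per free enzyme it runs at 145 /s. In delta resting dimer comes apart at about 0.487 /s. Slowest of these in delta, free enzyme dies at 0.0499 /s, faster to spent catalyst than to unfolded enzyme.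

Because complex falls apart far faster than it turns, turning stands in proportion to free enzyme, as dying does, so their ratio does not change with how long enzyme sits as dimer. This gives the quantity to carry, the budget: turning constant times binding constant times the concentration of enzyme charged, divided by the sum of the dying constants, which by our reckoning is the natural logarithm by which the charge lowers [substrate] before it is dead. In delta it is 0.291, so our estimate of the ceiling on product, one minus e to the minus budget, is 25.2%. With [substrate] held at its charge and dimer left aside, we reckon that in delta a share of 46.8% of the enzyme is dead within 20 s, which spends that share of the budget and gives us 12.7% of product.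

Gamma is best done in powers of ten. Going up to 50 °C, turning gains 0.910, binding loses 0.811 and dying costs 3.31, so gamma's budget is 1.77 × 10⁻⁴. The life of its free enzyme, 0.00972 s, is far shorter than the run, so gamma should stop at its ceiling, 0.0177%.

The forecast names delta, with 0.018% for gamma and 12.6% for delta, a little under our delta figure; its ground for gamma is that “the free enzyme dies within a fraction of a second”.

The simulation gives delta as the best flask, with 0.0177% in gamma and 12.5% in delta. Left for 200 s, delta stands at 25.2%, against the ceiling of 25.2% reckoned from the constants. The thing to watch is the dead share of the enzyme: at 20.0 s delta holds 3.59% as unfolded enzyme and 42.3% as spent catalyst, and that share of the budget gives 12.5% product.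

In the neighbour, gamma repeated at 25 °C, the budget is 0.142, which puts the ceiling at 13.2%. The computed product is 10.4%, below that ceiling, with 16.1% of the enzyme still free and 5.96% as complex at 20.0 s.

The numbers of this flask were set for the occasion; the flask was simulated.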